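**Plan**
Retrosynthetic cuts: the benzyl and C5''-methyl ethers; ring C of unit 2 at O1''–C2'', C2''–C3'' and C4''–C4a''; ring A of unit 1 at C5–C6 and C7–C8; ring C of unit 1 at O1–C2 and C4–C4a; the alkyne bonds C2–C3 and C3–C4; the C4'–O ether bond.
Forward order: diaryl ether (SNAr), arylpropiolic acid, pyranone ring C of unit 1, ring A of unit 1, acetyl group on ring A of unit 2, ring C of unit 2, deprotection.
Enabling feature: ring A of unit 1 (C4a, C5, C6, C7, C8, C8a) is a resorcinol ring with oxygen on C5 and C7, fused to the pyranone at C4a–C8a. C5 is therefore an ester carbon on C4a, C8 a methyl carbon on C8a, and C6–C7 one acetate unit.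
Stereochemistry: the target has no stereocentre; the E alkene of the chalcone and the racemic flavanone centre disappear in the oxidative cyclisation.

Key step: step 7

Remark on the chemistry: unit 1 is the flavone whose ring B carries the ether oxygen at C4' (unprimed and single-primed locants); unit 2 is the flavone etherified at C8 (double-primed locants). Compound 11 is drawn as the triketo form although it should exist as an enol. Flavanone 21 is racemic. The 2,4,6-trimethoxyphenoxy ring has a mirror plane, so its two free ring positions are equivalent.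

**Step 1**
Reactants: 1 2,4,6-trimethoxybenzaldehyde
Product: 3 2,4,6-trimethoxyphenol, via aryl formate 2 (not isolated)
Conditions: H2O2 (30% aq.), H2SO4 (cat.), MeOH, rt
Reagents that add atoms: hydrogen peroxide, OO
Why: Acid-catalysed Dakin (Baeyer–Villiger-type) oxidation, in which the electron-rich aryl group migrates to oxygen in the peroxide adduct and the formate is methanolysed in the same flask.

**Step 2**
Reactants: 3 2,4,6-trimethoxyphenol; 4 4-fluorobenzaldehyde
Product: 5 4-(2,4,6-trimethoxyphenoxy)benzaldehyde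
Conditions: K2CO3, DMF, 120 °C, argon
Reagents that add atoms: none
Why: Nucleophilic aromatic substitution, the para-formyl group stabilising the Meisenheimer adduct so that even the hindered phenoxide displaces fluoride.

**Step 3**
Reactants: 5 4-(2,4,6-trimethoxyphenoxy)benzaldehyde
Product: 6 2-[4-(2,2-dibromoethenyl)phenoxy]-1,3,5-trimethoxybenzene
Conditions: CBr4, PPh3, CH2Cl2, 0 °C
Reagents that add atoms: carbon tetrabromide, BrC(Br)(Br)Br
Why: First stage of the Corey–Fuchs sequence, a Wittig-type olefination of the aldehyde by the dibromomethylene ylide formed from PPh3 and CBr4.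

**Step 4**
Reactants: 6 2-[4-(2,2-dibromoethenyl)phenoxy]-1,3,5-trimethoxybenzene
Product: 8 3-[4-(2,4,6-trimethoxyphenoxy)phenyl]prop-2-ynoic acid, via lithium acetylide 7 (not isolated)
Conditions: n-BuLi (2.2 equiv), THF, −78 °C; CO2; aq. HCl
Reagents that add atoms: carbon dioxide, O=C=O
Why: Second stage of the Corey–Fuchs sequence, in which elimination and bromine–lithium exchange give the lithium acetylide that is carboxylated by CO2.

**Step 5**
Reactants: 8 3-[4-(2,4,6-trimethoxyphenoxy)phenyl]prop-2-ynoic acid; 9 ethyl acetoacetate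
Product: 11 ethyl 2-acetyl-3-oxo-5-[4-(2,4,6-trimethoxyphenoxy)phenyl]pent-4-ynoate, via acid chloride 10 (not isolated)
Conditions: 1-chloro-N,N,2-trimethylprop-1-en-1-amine, CH2Cl2, 0 °C to rt; then 9, MgCl2, pyridine, CH2Cl2, 0 °C to rt; aq. HCl
Reagents that add atoms: none
Why: Neutral acid chloride formation with the α-chloroenamine followed by C-acylation of the magnesium chelate of the β-keto ester (Rathke-type acylation), chelation directing the acyl group to carbon and not to oxygen.

**Step 6**
Reactants: 11 ethyl 2-acetyl-3-oxo-5-[4-(2,4,6-trimethoxyphenoxy)phenyl]pent-4-ynoate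
Product: 12 ethyl 2-methyl-4-oxo-6-[4-(2,4,6-trimethoxyphenoxy)phenyl]-4H-pyran-3-carboxylate
Conditions: TfOH (10 mol%), CH2Cl2, rt
Reagents that add atoms: none
Why: Brønsted-acid-catalysed intramolecular oxa-Michael addition (6-endo-dig) of the acetyl enol oxygen to the β-carbon of the protonated ynone, the five-membered alternative requiring an anti-Michael attack at the α-carbon.

**Step 7**
Reactants: 12 ethyl 2-methyl-4-oxo-6-[4-(2,4,6-trimethoxyphenoxy)phenyl]-4H-pyran-3-carboxylate; 13 ethyl acetate
Product: 15 5,7-dihydroxy-2-[4-(2,4,6-trimethoxyphenoxy)phenyl]-4H-chromen-4-one, via acetonylpyranone ester 14 (not isolated)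
Conditions: LiN(i-Pr)2 (2.0 equiv), THF, −78 °C; EtOAc (2.5 equiv), −78 to −20 °C; LiN(i-Pr)2 (3.0 equiv), −78 °C to rt; aq. HCl
Reagents that add atoms: none
Why: Proposed new method: the amide base should remove a proton from the methyl group on C2 of the pyranone (the future C8), which is vinylogous to both the ring carbonyl and the ester, and the lateral anion should be acylated at carbon by ethyl acetate, the ester enolate formed from the second equivalent of base taking up the acidic proton of 14 so that no lateral anion is lost as a base; the second charge of base then deprotonates the terminal methyl group, this carbanion (C6) adds to the neighbouring ester carbonyl (C5), ethoxide leaves and the triketone tautomerises to the resorcinol dianion. The closest known reaction types are the lateral lithiation and acylation of ortho-toluate esters with Dieckmann-type closure to naphthalene-1,3-diols, and the lateral lithiation of 2-methyl-4-pyranones. Ring A closes in a 6-exo-trig Claisen (Dieckmann) mode. No stereocentre is formed. The step needs attack on the ester by carbon C6 and not by the enolate oxygen (which would give a fused lactone); the much higher nucleophilicity of the terminal carbon of the 1,3-dianion and the irreversible aromatisation should secure this. It also needs the electrophilic ring positions of the pyranone to stay untouched, which the anionic side chain and the hindered base should ensure.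

**Step 8**
Reactants: 15 5,7-dihydroxy-2-[4-(2,4,6-trimethoxyphenoxy)phenyl]-4H-chromen-4-one
Product: 16 5-hydroxy-7-methoxy-2-[4-(2,4,6-trimethoxyphenoxy)phenyl]-4H-chromen-4-one
Conditions: MeI (1.1 equiv), K2CO3, acetone, reflux
Reagents that add atoms: iodomethane, CI
Why: Williamson O-methylation that should stop at the C7 hydroxyl because the C5 hydroxyl is hydrogen-bonded to the C4 carbonyl and far less nucleophilic.

**Step 9**
Reactants: 16 5-hydroxy-7-methoxy-2-[4-(2,4,6-trimethoxyphenoxy)phenyl]-4H-chromen-4-one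
Product: 18 2-[4-(3-acetyl-2-hydroxy-4,6-dimethoxyphenoxy)phenyl]-5-hydroxy-7-methoxy-4H-chromen-4-one, via trimethoxy ketone 17 (not isolated)
Conditions: AcCl, AlCl3 (excess), CH2Cl2, 0 °C to rt; aq. HCl
Reagents that add atoms: acetyl chloride, CC(Cl)=O
Why: Friedel–Crafts acylation at one of the two equivalent free positions of the most electron-rich ring, followed by chelation-assisted cleavage of the more crowded ortho-methoxy group (flanked by acetyl and aryloxy), the behaviour known for 1,2,3,5-tetramethoxybenzene under the same conditions.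

**Step 10**
Reactants: 18 2-[4-(3-acetyl-2-hydroxy-4,6-dimethoxyphenoxy)phenyl]-5-hydroxy-7-methoxy-4H-chromen-4-one; 19 4-(benzyloxy)benzaldehyde
Product: 20 2-[4-(3-{(E)-3-[4-(benzyloxy)phenyl]prop-2-enoyl}-2-hydroxy-4,6-dimethoxyphenoxy)phenyl]-5-hydroxy-7-methoxy-4H-chromen-4-one
Conditions: KOH (aq.), EtOH/THF, rt; aq. HCl
Reagents that add atoms: none
Why: Claisen–Schmidt aldol condensation of the methyl ketone with a non-enolisable aldehyde, dehydration giving the conjugated E alkene while the flavone of unit 1 is shielded as its phenoxide at room temperature.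

**Step 11**
Reactants: 20 the chalcone of step 10
Product: 22 2-[4-(benzyloxy)phenyl]-8-[4-(5-hydroxy-7-methoxy-4-oxo-4H-chromen-2-yl)phenoxy]-5,7-dimethoxy-4H-chromen-4-one, via flavanone 21 (not isolated)
Conditions: I2 (10 mol%), DMSO, 130 °C
Reagents that add atoms: none
Why: Iodine/DMSO oxidative cyclisation of a 2'-hydroxychalcone, by oxa-Michael closure to the flavanone, α-iodination and loss of HI, with DMSO reoxidising iodide.

**Step 12**
Reactants: 22 the benzyl-protected biflavone of step 11
Product: 23 5-hydroxy-8-[4-(5-hydroxy-7-methoxy-4-oxo-4H-chromen-2-yl)phenoxy]-2-(4-hydroxyphenyl)-7-methoxy-4H-chromen-4-one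
Conditions: BCl3, pentamethylbenzene, CH2Cl2, −78 to 0 °C; then H2O
Reagents that add atoms: none
Why: Lewis-acid ether cleavage in which BCl3 chelated by the C4'' carbonyl removes only the peri C5'' methyl group and also cleaves the benzyl ether (cation trapped by pentamethylbenzene), the C7 and C7'' methoxy groups lacking such activation.

**Compound list**
1 | 2,4,6-trimethoxybenzaldehyde | COc1cc(OC)c(C=O)c(OC)c1 | starting material
2 | 2,4,6-trimethoxyphenyl formate | COc1cc(OC)c(OC=O)c(OC)c1 | intermediate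
3 | 2,4,6-trimethoxyphenol | COc1cc(OC)c(O)c(OC)c1 | intermediate
4 | 4-fluorobenzaldehyde | O=Cc1ccc(F)cc1 | starting material
5 | 4-(2,4,6-trimethoxyphenoxy)benzaldehyde | COc1cc(OC)c(Oc2ccc(C=O)cc2)c(OC)c1 | intermediate
6 | 2-[4-(2,2-dibromoethenyl)phenoxy]-1,3,5-trimethoxybenzene | COc1cc(OC)c(Oc2ccc(C=C(Br)Br)cc2)c(OC)c1 | intermediate
7 | lithium [4-(2,4,6-trimethoxyphenoxy)phenyl]acetylide | [Li]C#Cc1ccc(Oc2c(OC)cc(OC)cc2OC)cc1 | intermediate
8 | 3-[4-(2,4,6-trimethoxyphenoxy)phenyl]prop-2-ynoic acid | OC(=O)C#Cc1ccc(Oc2c(OC)cc(OC)cc2OC)cc1 | intermediate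
9 | ethyl acetoacetate | CCOC(=O)CC(C)=O | starting material
10 | 3-[4-(2,4,6-trimethoxyphenoxy)phenyl]prop-2-ynoyl chloride | ClC(=O)C#Cc1ccc(Oc2c(OC)cc(OC)cc2OC)cc1 | intermediate
11 | ethyl 2-acetyl-3-oxo-5-[4-(2,4,6-trimethoxyphenoxy)phenyl]pent-4-ynoate | CCOC(=O)C(C(C)=O)C(=O)C#Cc1ccc(Oc2c(OC)cc(OC)cc2OC)cc1 | intermediate
12 | ethyl 2-methyl-4-oxo-6-[4-(2,4,6-trimethoxyphenoxy)phenyl]-4H-pyran-3-carboxylate | CCOC(=O)c1c(C)oc(-c2ccc(Oc3c(OC)cc(OC)cc3OC)cc2)cc1=O | intermediate
13 | ethyl acetate | CCOC(C)=O | starting material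
14 | ethyl 4-oxo-2-(2-oxopropyl)-6-[4-(2,4,6-trimethoxyphenoxy)phenyl]-4H-pyran-3-carboxylate | CCOC(=O)c1c(CC(C)=O)oc(-c2ccc(Oc3c(OC)cc(OC)cc3OC)cc2)cc1=O | intermediate
15 | 5,7-dihydroxy-2-[4-(2,4,6-trimethoxyphenoxy)phenyl]-4H-chromen-4-one | COc1cc(OC)c(Oc2ccc(-c3cc(=O)c4c(O)cc(O)cc4o3)cc2)c(OC)c1 | intermediate
16 | 5-hydroxy-7-methoxy-2-[4-(2,4,6-trimethoxyphenoxy)phenyl]-4H-chromen-4-one | COc1cc(O)c2c(=O)cc(-c3ccc(Oc4c(OC)cc(OC)cc4OC)cc3)oc2c1 | intermediate
17 | 2-[4-(3-acetyl-2,4,6-trimethoxyphenoxy)phenyl]-5-hydroxy-7-methoxy-4H-chromen-4-one | COc1cc(O)c2c(=O)cc(-c3ccc(Oc4c(OC)cc(OC)c(C(C)=O)c4OC)cc3)oc2c1 | intermediate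
18 | 2-[4-(3-acetyl-2-hydroxy-4,6-dimethoxyphenoxy)phenyl]-5-hydroxy-7-methoxy-4H-chromen-4-one | COc1cc(O)c2c(=O)cc(-c3ccc(Oc4c(OC)cc(OC)c(C(C)=O)c4O)cc3)oc2c1 | intermediate
19 | 4-(benzyloxy)benzaldehyde | O=Cc1ccc(OCc2ccccc2)cc1 | starting material
20 | 2-[4-(3-{(E)-3-[4-(benzyloxy)phenyl]prop-2-enoyl}-2-hydroxy-4,6-dimethoxyphenoxy)phenyl]-5-hydroxy-7-methoxy-4H-chromen-4-one | COc1cc(O)c2c(=O)cc(-c3ccc(Oc4c(OC)cc(OC)c(C(=O)/C=C/c5ccc(OCc6ccccc6)cc5)c4O)cc3)oc2c1 | intermediate
21 | 2-[4-(benzyloxy)phenyl]-8-[4-(5-hydroxy-7-methoxy-4-oxo-4H-chromen-2-yl)phenoxy]-5,7-dimethoxychroman-4-one (racemic) | COc1cc(OC)c2c(c1Oc1ccc(-c3cc(=O)c4c(O)cc(OC)cc4o3)cc1)OC(c1ccc(OCc3ccccc3)cc1)CC2=O | intermediate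
22 | 2-[4-(benzyloxy)phenyl]-8-[4-(5-hydroxy-7-methoxy-4-oxo-4H-chromen-2-yl)phenoxy]-5,7-dimethoxy-4H-chromen-4-one | COc1cc(OC)c2c(=O)cc(-c3ccc(OCc4ccccc4)cc3)oc2c1Oc1ccc(-c2cc(=O)c3c(O)cc(OC)cc3o2)cc1 | intermediate
23 | 5-hydroxy-8-[4-(5-hydroxy-7-methoxy-4-oxo-4H-chromen-2-yl)phenoxy]-2-(4-hydroxyphenyl)-7-methoxy-4H-chromen-4-one | COc1cc(O)c2c(=O)cc(-c3ccc(Oc4c(OC)cc(O)c5c(=O)cc(-c6ccc(O)cc6)oc45)cc3)oc2c1 | target

**Step count**
Total steps: 12. Longest linear sequence: 12 steps (from 1).

**Steps most likely to fail**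

Step 7. The lateral anion may be consumed by proton transfer before C-acylation is complete, the acetonyl intermediate may close through oxygen to a fused lactone, or the pyranone ring may be opened by nucleophilic attack. The fallback uses only known chemistry; it sets out from 5 and comes back at 16. Aldehyde 5 would be condensed with commercial 1-(2-hydroxy-4,6-dimethoxyphenyl)ethanone (KOH, EtOH, rt; Claisen–Schmidt) to the chalcone (E)-1-(2-hydroxy-4,6-dimethoxyphenyl)-3-[4-(2,4,6-trimethoxyphenoxy)phenyl]prop-2-en-1-one F1. I2 (cat.) in DMSO at 130 °C would close it to 5,7-dimethoxy-2-[4-(2,4,6-trimethoxyphenoxy)phenyl]-4H-chromen-4-one F2. BCl3 in CH2Cl2 at 0 °C would then cleave only the methyl ether peri to the carbonyl and give 16. Ring A of unit 1 would then come from the acetophenone, and steps 3 to 8 would not be needed.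

Step 9. The aluminium reagent may cleave the ortho-methoxy group next to the ring C–H instead of the one next to the aryloxy group, which would lead on to the 6''-linked isomer, or it may cleave both. The fallback sets out from 16 and comes back at 18. Acylation with Ac2O and BF3·OEt2 would give 17, now isolated. Excess BCl3 in CH2Cl2 at rt would remove both carbonyl-flanking methyl groups to give 2-[4-(3-acetyl-2,4-dihydroxy-6-methoxyphenoxy)phenyl]-5-hydroxy-7-methoxy-4H-chromen-4-one F3. One equivalent of MeI with K2CO3 in acetone should then methylate the less hindered hydroxyl, the one flanked by acetyl and aryloxy staying chelated, which gives 18. Regiocontrol then rests on selective alkylation and no longer on selective dealkylation.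

Step 6. The enol may close through the α-carbon of the alkyne to a five-membered alkylidenefuranone or through the ester oxygen, and the triacylmethane may lose its acetyl group. The fallback sets out from 8 and comes back at 12. LiCl in AcOH at 70 °C would add HCl across the triple bond (anti addition, chloride at the benzylic carbon) to give (Z)-3-chloro-3-[4-(2,4,6-trimethoxyphenoxy)phenyl]prop-2-enoic acid F4. The chloroenamine of step 5 would convert it into (Z)-3-chloro-3-[4-(2,4,6-trimethoxyphenoxy)phenyl]prop-2-enoyl chloride F5 (not isolated). This would acylate the magnesium chelate of 9 to ethyl (Z)-2-acetyl-5-chloro-3-oxo-5-[4-(2,4,6-trimethoxyphenoxy)phenyl]pent-4-enoate F6 (not isolated). With pyridine in the same flask the enol oxygen would displace chloride by addition–elimination at the only electrophilic alkene carbon, so that only the six-membered ring of 12 can form.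

**Further compounds**
F1 | step 7 | (E)-1-(2-hydroxy-4,6-dimethoxyphenyl)-3-[4-(2,4,6-trimethoxyphenoxy)phenyl]prop-2-en-1-one | COc1cc(O)c(C(=O)/C=C/c2ccc(Oc3c(OC)cc(OC)cc3OC)cc2)c(OC)c1
F2 | step 7 | 5,7-dimethoxy-2-[4-(2,4,6-trimethoxyphenoxy)phenyl]-4H-chromen-4-one | COc1cc(OC)c2c(=O)cc(-c3ccc(Oc4c(OC)cc(OC)cc4OC)cc3)oc2c1
F3 | step 9 | 2-[4-(3-acetyl-2,4-dihydroxy-6-methoxyphenoxy)phenyl]-5-hydroxy-7-methoxy-4H-chromen-4-one | COc1cc(O)c2c(=O)cc(-c3ccc(Oc4c(OC)cc(O)c(C(C)=O)c4O)cc3)oc2c1
F4 | step 6 | (Z)-3-chloro-3-[4-(2,4,6-trimethoxyphenoxy)phenyl]prop-2-enoic acid | OC(=O)/C=C(\Cl)c1ccc(Oc2c(OC)cc(OC)cc2OC)cc1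
F5 | step 6 | (Z)-3-chloro-3-[4-(2,4,6-trimethoxyphenoxy)phenyl]prop-2-enoyl chloride | ClC(=O)/C=C(\Cl)c1ccc(Oc2c(OC)cc(OC)cc2OC)cc1
F6 | step 6 | ethyl (Z)-2-acetyl-5-chloro-3-oxo-5-[4-(2,4,6-trimethoxyphenoxy)phenyl]pent-4-enoate | CCOC(=O)C(C(C)=O)C(=O)/C=C(\Cl)c1ccc(Oc2c(OC)cc(OC)cc2OC)cc1
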